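**Retrosynthetic overview**
1. The epoxide is made last from alkene 39 (bromohydrin, then base). 39 comes from an aldol condensation joining aldehyde 21 (left half with both linker carbons) to C5′ of cycloheptenone 32 (right half), then hydrogenation and enol triflate methylation (C6′–Me, C6′=C7′).
2. Left half (benzoxepine numbering): the oxepane (O1, C2, C3, C4, C5, C5a, C9a) is grown from the six-membered 2,2-dimethyltetrahydropyran-3-one 15 by insertion of one carbon (C4) with Me3SiCHN2. The new C3–C4 bond and the seven-membered ring arise in the same operation.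
3. Enabling feature: the carbinol carbon C3 lies between the fully substituted, oxygen-bearing C2 (O1–CMe2) and the C4H2–C5H2 bridge to quaternary C5a. At the ketone level only the CH2 side can migrate, so the trans-fused pyranone expands on one side only.
4. Right half (azulene numbering, primed): copper-catalysed conjugate addition sets C3a′, an SmI2 ketyl–enone closure builds the cyclopentane (C1′, C8a′), and cyclopropanation/FeCl3 opening expands the cyclohexanone to the cycloheptenone.
5. Ring order: left cyclohexane (steps 1–6), pyran (8), oxepane (12); right cyclohexene (16–19), cyclopentane (20), cycloheptene (22–23); epoxide (30).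

Key step: step 12

Assumption: the hydrolase in step 2 and the ligand antipode in step 16 are taken to induce the sense that leads to the drawn enantiomers; otherwise the recovered acetate (after methanolysis) or the antipodal ligand is used.

Step 1
Reactants: 1 3-ethoxycyclohex-2-en-1-one
Product: 2 rac-4-ethoxy-2-oxocyclohex-3-en-1-yl acetate
Conditions: Mn(OAc)3, benzene, reflux (Dean–Stark)
Reagents that add atoms: manganese triacetate, CC(=O)[O-].CC(=O)[O-].CC(=O)[O-].[Mn+3]
Why: Mn(OAc)3 α′-acetoxylation of an enone should functionalise only the enolisable CH2 next to the carbonyl of the vinylogous ester.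

Step 2
Reactants: 2 rac-4-ethoxy-2-oxocyclohex-3-en-1-yl acetate
Product: 3 (R)-3-ethoxy-6-hydroxycyclohex-2-en-1-one
Conditions: lipase (Amano PS), pH 7 phosphate buffer/t-BuOMe, 30 °C, stopped near half conversion; unreacted (S)-2 separated
Reagents that add atoms: none
Why: Enzymatic kinetic resolution (lipase-catalysed ester hydrolysis) of the α′-acetoxy enone should set the absolute configuration of the future C9a.

Step 3
Reactants: 3 (R)-3-ethoxy-6-hydroxycyclohex-2-en-1-one
Product: 4 (R)-6-[(tert-butyldimethylsilyl)oxy]-3-ethoxycyclohex-2-en-1-one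
Conditions: TBSCl, imidazole, DMF, rt
Reagents that add atoms: TBSCl, CC(C)(C)[Si](C)(C)Cl
Why: Standard silylation of a secondary alcohol; the ether will later direct the conjugate addition.

Step 4
Reactants: 4 (R)-6-[(tert-butyldimethylsilyl)oxy]-3-ethoxycyclohex-2-en-1-one
Product: 6 (R)-4-[(tert-butyldimethylsilyl)oxy]-3-methylcyclohex-2-en-1-one, via methyllithium adduct 5 (not isolated)
Conditions: MeLi, THF, −78 °C; then 1 M HCl, 0 °C
Reagents that add atoms: methyllithium, C[Li]; water, O
Why: Stork–Danheiser transposition (1,2-addition to the vinylogous ester, then hydrolysis and dehydration) should give the β-methyl enone with the silyloxy stereocentre now at the γ-carbon.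

Step 5
Reactants: 6 (R)-4-[(tert-butyldimethylsilyl)oxy]-3-methylcyclohex-2-en-1-one
Product: 7 tert-butyldimethyl{[(1R,2R)-2-methyl-2-(3-methylbut-2-en-1-yl)-4-(trimethylsilyloxy)cyclohex-3-en-1-yl]oxy}silane (prenyl trans to OTBS)
Conditions: prenylmagnesium chloride, CuBr·SMe2, Me3SiCl, THF, −78 °C
Reagents that add atoms: prenylmagnesium chloride, CC(C)=CC[Mg]Cl; chlorotrimethylsilane, C[Si](C)(C)Cl
Why: Conjugate addition of an allylic copper reagent with silyl trapping should occur anti to the γ-silyloxy group through the unsubstituted allyl terminus, which sets the quaternary centre (future C5a, prenyl trans to oxygen) and fixes the enolate regiochemistry.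

Step 6
Reactants: 7 silyl enol ether
Product: 9 (3R,4R)-4-[(tert-butyldimethylsilyl)oxy]-3-methyl-3-(3-methylbut-2-en-1-yl)-2-(prop-2-en-1-yl)cyclohexan-1-one (C2 epimers), via lithium enolate 8 (not isolated)
Conditions: MeLi, THF, 0 °C; then allyl iodide, HMPA, −78 → 0 °C
Reagents that add atoms: allyl iodide, C=CCI
Why: Regiospecific enolate generation from the silyl enol ether and enolate alkylation with a reactive allylic iodide; the new α-centre is left as an epimer mixture and equilibrated in step 8.

Step 7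
Reactants: 9 silyl ether ketone
Product: 10 (3R,4R)-4-hydroxy-3-methyl-3-(3-methylbut-2-en-1-yl)-2-(prop-2-en-1-yl)cyclohexan-1-one (C2 epimers)
Conditions: Bu4NF, THF, rt
Reagents that add atoms: none
Why: Fluoride desilylation frees the hydroxyl that becomes the ring oxygen O1.

Step 8
Reactants: 10 hydroxy ketone
Product: 12 (4aR,5R,8aR)-3-hydroxy-2,2,4a-trimethyl-5-(prop-2-en-1-yl)octahydro-6H-chromen-6-one (trans-fused, C3 epimers), via epoxy alcohol 11 (not isolated)
Conditions: mCPBA, NaHCO3, CH2Cl2, 0 °C; then CSA (cat.), 0 °C → rt; then DBU, rt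
Reagents that add atoms: mCPBA, OOC(=O)c1cccc(Cl)c1
Why: Prilezhaev epoxidation of the trisubstituted alkene (faster than the terminal one) and acid-catalysed 6-endo epoxide opening at the tertiary carbon by the trans-disposed hydroxyl (5-exo would need a trans-fused tetrahydrofuran) should give the trans-fused pyran; DBU then equilibrates the ketone α-carbon to the equatorial allyl isomer, and the carbinol epimers are inconsequential.

Step 9
Reactants: 12 pyranol ketone
Product: 13 (4aR,5R,6S,8aR)-2,2,4a,6-tetramethyl-5-(prop-2-en-1-yl)octahydro-2H-chromene-3,6-diol (C3 epimers)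
Conditions: MeMgBr, CeCl3, THF, −78 °C
Reagents that add atoms: methylmagnesium bromide, C[Mg]Br
Why: Grignard addition to the ketone; axial approach is blocked by the syn-axial angular methyl, so equatorial attack should give the axial tertiary alcohol cis to that methyl (future C7).

Step 10
Reactants: 13 diol
Product: 14 (4aR,5R,6S,8aR)-6-hydroxy-2,2,4a,6-tetramethyl-5-(prop-2-en-1-yl)hexahydro-2H-chromen-3(4H)-one
Conditions: Dess–Martin periodinane, NaHCO3, CH2Cl2, rt
Reagents that add atoms: none
Why: Dess–Martin oxidation converts only the secondary carbinol (both epimers) into the pyran-3-one; the tertiary alcohol cannot react.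

Step 11
Reactants: 14 hydroxy pyranone
Product: 15 (4aR,5R,6S,8aR)-2,2,4a,6-tetramethyl-5-(prop-2-en-1-yl)-6-(triethylsilyloxy)hexahydro-2H-chromen-3(4H)-one
Conditions: Et3SiOTf, 2,6-lutidine, CH2Cl2, −78 °C
Reagents that add atoms: triethylsilyl triflate, CC[Si](CC)(CC)OS(=O)(=O)C(F)(F)F
Why: Silylation of the tertiary alcohol keeps it from being O-methylated by the diazo reagent in the next step.

Step 12
Reactants: 15 silylated pyranone
Product: 17 (5aR,6R,7S,9aR)-2,2,5a,7-tetramethyl-6-(prop-2-en-1-yl)-7-(triethylsilyloxy)octahydro-1-benzoxepin-3(2H)-one, via α-silyl ketone 16 (not isolated)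
Conditions: Me3SiCHN2, BF3·OEt2, CH2Cl2, −78 °C; then K2CO3, MeOH, rt
Reagents that add atoms: trimethylsilyldiazomethane, C[Si](C)(C)C=[N+]=[N-]
Why: The BF3-activated C3 carbonyl of the α-alkoxy ketone is attacked by the diazo carbon (new C3–C4 bond) to give a β-diazonium alkoxide, and the antiperiplanar C5 methylene then shifts from C3 to C4 with loss of N2, so the oxepan-3-one forms by 1,2-shift ring enlargement (six to seven ring atoms) rather than by end-to-end cyclisation; K2CO3/MeOH then C-desilylates 16. The closest known reaction type is the Lewis-acid-promoted trimethylsilyldiazomethane homologation of fused tetrahydropyran-3-ones to oxepan-3-ones (a Tiffeneau–Demjanov-type diazo ring expansion). No stereocentre is created, and C5a, C6, C7 and C9a are not enolisable or otherwise involved, so they are carried through unchanged. The step needs migration of the C5 methylene in preference to C2, which is secured because C2 is quaternary, crowded by two methyl groups and inductively deactivated by O1. It also needs single homologation, which the bulky silyl group in 16, the lower reactivity of the seven-membered ketone and a slight excess of reagent at low temperature should secure; the terminal alkene and the silyl ether are inert.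

Step 13
Reactants: 17 oxepanone
Product: 18 (3R,5aR,6R,7S,9aR)-2,2,5a,7-tetramethyl-6-(prop-2-en-1-yl)-7-(triethylsilyloxy)decahydro-1-benzoxepin-3-ol
Conditions: (S)-2-methyl-CBS-oxazaborolidine (cat.), catecholborane, toluene, −78 °C
Reagents that add atoms: none
Why: Corey–Bakshi–Shibata reduction; with quaternary C2 as the large and C4H2 as the small substituent, the (S)-catalyst should give the (3R)-alcohol under reagent control, and catecholborane leaves the terminal alkene alone.

Step 14
Reactants: 18 oxepanol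
Product: 19 bis(triethylsilyl) ether of 18
Conditions: Et3SiOTf, 2,6-lutidine, CH2Cl2, −78 → 0 °C
Reagents that add atoms: triethylsilyl triflate, CC[Si](CC)(CC)OS(=O)(=O)C(F)(F)F
Why: Silylation of the secondary alcohol protects it during the aldol condensation sequence.

Step 15
Reactants: 19 bis-silyl ether
Product: 21 2-[(3R,5aR,6R,7S,9aR)-2,2,5a,7-tetramethyl-3,7-bis(triethylsilyloxy)decahydro-1-benzoxepin-6-yl]acetaldehyde, via ozonide 20 (not isolated)
Conditions: O3, CH2Cl2, −78 °C; then PPh3, −78 °C → rt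
Reagents that add atoms: ozone, [O-][O+]=O
Why: Ozonolysis of the only remaining alkene gives the aldehyde that carries both linker carbons.

Step 16
Reactants: 22 4,4-dimethylcyclohex-2-en-1-one
Product: 24 (R)-3-(but-3-en-1-yl)-4,4-dimethylcyclohex-1-en-1-yl trifluoromethanesulfonate, via magnesium enolate 23 (not isolated)
Conditions: but-3-enylmagnesium bromide, CuBr·SMe2 (cat.), (R)-1-[(SP)-2-(diphenylphosphino)ferrocenyl]ethyldicyclohexylphosphine (cat.), t-BuOMe, −75 °C; then PhNTf2, THF, −75 → 0 °C
Reagents that add atoms: but-3-enylmagnesium bromide, C=CCC[Mg]Br; N-phenylbis(trifluoromethanesulfonimide), O=S(=O)(N(c1ccccc1)S(=O)(=O)C(F)(F)F)C(F)(F)F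
Why: Copper-catalysed asymmetric conjugate addition of a Grignard reagent sets the future C3a′ next to the gem-dimethyl carbon, and O-triflation of the regiodefined enolate fixes the alkene position.

Step 17
Reactants: 24 enol triflate
Product: 25 (R)-3-(but-3-en-1-yl)-4,4-dimethylcyclohex-1-ene
Conditions: Pd(OAc)2 (cat.), PPh3, HCO2H, Bu3N, DMF, 60 °C
Reagents that add atoms: none
Why: Palladium-catalysed formate reduction of an enol triflate gives the alkene without moving the double bond.

Step 18
Reactants: 25 diene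
Product: 26 (R)-4-(6,6-dimethylcyclohex-2-en-1-yl)butan-2-one
Conditions: PdCl2 (cat.), CuCl, O2 (1 atm), DMF/H2O, rt
Reagents that add atoms: water, O
Why: Wacker–Tsuji oxidation converts the terminal alkene into the methyl ketone in preference to the cyclic 1,2-disubstituted alkene.

Step 19
Reactants: 26 ketone
Product: 27 (R)-5,5-dimethyl-4-(3-oxobutyl)cyclohex-2-en-1-one
Conditions: Rh2(cap)4 (cap = caprolactamate, cat.), t-BuOOH, K2CO3, CH2Cl2, rt
Reagents that add atoms: tert-butyl hydroperoxide, CC(C)(C)OO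
Why: Dirhodium-catalysed allylic oxidation; hydrogen abstraction should occur at the ring CH2 rather than at the hindered tertiary allylic C–H next to the CMe2 group, giving the enone with the stereocentre at its γ-carbon.

Step 20
Reactants: 27 keto enone
Product: 28 (1R,3aR,7aR)-1-hydroxy-1,4,4-trimethyloctahydro-6H-inden-6-one (cis-fused, OH cis to the ring-fusion hydrogens)
Conditions: SmI2, HMPA, t-BuOH, THF, −78 → 0 °C
Reagents that add atoms: none
Why: SmI2 ketyl–olefin (ketone–enone) reductive cyclisation, 5-exo-trig onto the enone β-carbon; the tether enforces cis ring fusion, and the samarium-bound ketyl oxygen should stay on the convex face, anti to the ring CH2C=O, so the hydroxyl ends up cis to the ring-fusion hydrogens.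

Step 21
Reactants: 28 hydroxy ketone
Product: 29 triethylsilyl enol ether (double bond towards the ring-fusion side) and tertiary triethylsilyl ether of 28
Conditions: LiN(i-Pr)2 (2.3 equiv), THF, −78 °C; then Et3SiCl, HMPA, −78 → 0 °C
Reagents that add atoms: chlorotriethylsilane, CC[Si](CC)(CC)Cl
Why: Kinetic enolate formation should occur at the CH2 remote from the CMe2 group, and O-silylation traps both the enolate and the tertiary alkoxide.

Step 22
Reactants: 29 silyl enol ether
Product: 30 siloxycyclopropane (CH2 added across the enol ether double bond of 29)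
Conditions: Et2Zn, CH2I2, CH2Cl2, 0 °C → rt
Reagents that add atoms: diiodomethane, ICI
Why: Simmons–Smith cyclopropanation (Furukawa variant) of the electron-rich silyl enol ether; the cyclopropane stereocentres are lost in the next step.

Step 23
Reactants: 30 siloxycyclopropane
Product: 32 cis-fused 1,4,4-trimethyl-1-(triethylsilyloxy)-2,3,3a,4,5,8a-hexahydroazulen-6(1H)-one, via β-chloro ketone 31 (not isolated)
Conditions: FeCl3, DMF, 0 °C; then NaOAc, MeOH, 60 °C
Reagents that add atoms: none
Why: Saegusa–Ito ring expansion: the alkoxy radical cleaves the ring-fusion bond of the cyclopropane to the ring-enlarged β-keto radical, which is chlorinated, and NaOAc eliminates HCl, so the one-carbon insertion is regiospecific and leaves an enone enolisable only at C5′.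

Step 24
Reactants: 32 cycloheptenone; 21 aldehyde
Product: 33 aldol adduct (β-hydroxy ketone, mixture at C5′ and at the carbinol carbon)
Conditions: LiN(i-Pr)2, 32, THF, −78 °C; then 21, −78 °C
Reagents that add atoms: none
Why: Directed aldol addition of the cross-conjugated lithium enolate (deprotonation is possible only at C5′) to the unhindered aldehyde; both new stereocentres are erased in steps 25–26.

Step 25
Reactants: 33 aldol adduct
Product: 35 cross-conjugated dienone (exocyclic C5′ alkylidene, E/Z mixture), via mesylate 34 (not isolated)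
Conditions: MsCl, Et3N, CH2Cl2, 0 °C; then DBU, rt
Reagents that add atoms: none
Why: Mesylation and E1cB elimination complete the aldol condensation.

Step 26
Reactants: 35 dienone
Product: 36 saturated ketone with the C5′ hydrogen cis to the ring-fusion hydrogens
Conditions: H2 (3 atm), Pd/C, EtOAc, rt
Reagents that add atoms: none
Why: Heterogeneous hydrogenation of both C=C bonds; H2 should be delivered from the convex face of the cis-fused bicycle, which places H-5′ syn to H-3a′ and H-8a′ and the side chain on the cyclopentane face.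

Step 27
Reactants: 36 ketone
Product: 37 enol triflate (C6′=C7′)
Conditions: KN(SiMe3)2, THF, −78 °C; then PhNTf2, −78 → 0 °C
Reagents that add atoms: N-phenylbis(trifluoromethanesulfonimide), O=S(=O)(N(c1ccccc1)S(=O)(=O)C(F)(F)F)C(F)(F)F
Why: Kinetic enolisation at the C7′ methylene (C5′ is a hindered methine next to CMe2) and O-triflation fix the alkene regiochemistry.

Step 28
Reactants: 37 enol triflate
Product: 38 tris(triethylsilyl) ether of 39
Conditions: Fe(acac)3 (cat.), MeMgBr, THF/NMP, −30 → 0 °C
Reagents that add atoms: methylmagnesium bromide, C[Mg]Br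
Why: Iron-catalysed cross-coupling of an alkenyl triflate with a methyl Grignard reagent (Kochi-type coupling) installs the C6′ methyl on the trisubstituted alkene.

Step 29
Reactants: 38 tris-silyl ether
Product: 39 (3R,5aR,6R,7S,9aR)-6-{2-[1-hydroxy-1,4,4,6-tetramethyl-1,2,3,3a,4,5,8,8a-octahydroazulen-5-yl]ethyl}-2,2,5a,7-tetramethyldecahydro-1-benzoxepine-3,7-diol (sipholenol A skeleton; right half as in the SMILES)
Conditions: Bu4NF, THF, rt
Reagents that add atoms: none
Why: Fluoride desilylation removes all three triethylsilyl ethers before the acid- and base-sensitive epoxide is present.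

Step 30
Reactants: 39 triol alkene
Product: 41 CNP0216138.1 (epoxide oxygen syn to the C5′ side chain), via bromohydrin 40 (not isolated)
Conditions: NBS, THF/H2O, 0 °C; then K2CO3, MeOH, 0 °C → rt
Reagents that add atoms: water, O
Why: Bromohydrin formation and intramolecular Williamson closure: Br+ should add to the less hindered alkene face (anti to the side chain), water opens anti at tertiary C6′, and SN2 closure with inversion at C7′ places the oxygen on the face opposite to that reached by direct peracid attack, as the target requires.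

**Compound list**
1 | 3-ethoxycyclohex-2-en-1-one | CCOC1=CC(=O)CCC1 | starting material
2 | rac-4-ethoxy-2-oxocyclohex-3-en-1-yl acetate | CCOC1=CC(=O)C(OC(C)=O)CC1 | intermediate
3 | (R)-3-ethoxy-6-hydroxycyclohex-2-en-1-one | O[C@@H]1CCC(OCC)=CC1=O | intermediate
4 | (R)-6-[(tert-butyldimethylsilyl)oxy]-3-ethoxycyclohex-2-en-1-one | CC(C)(C)[Si](C)(C)O[C@@H]1CCC(OCC)=CC1=O | intermediate
5 | methyllithium adduct of 4 (tertiary carbinol, epimers; not isolated) | CC(C)(C)[Si](C)(C)O[C@@H]1CCC(OCC)=CC1(C)O | intermediate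
6 | (R)-4-[(tert-butyldimethylsilyl)oxy]-3-methylcyclohex-2-en-1-one | CC(C)(C)[Si](C)(C)O[C@@H]1CCC(=O)C=C1C | intermediate
7 | tert-butyldimethyl{[(1R,2R)-2-methyl-2-(3-methylbut-2-en-1-yl)-4-(trimethylsilyloxy)cyclohex-3-en-1-yl]oxy}silane | CC(C)(C)[Si](C)(C)O[C@@H]1CCC(O[Si](C)(C)C)=C[C@@]1(C)CC=C(C)C | intermediate
8 | lithium enolate corresponding to 7 (not isolated) | CC(C)(C)[Si](C)(C)O[C@@H]1CCC(O[Li])=C[C@@]1(C)CC=C(C)C | intermediate
9 | (3R,4R)-4-[(tert-butyldimethylsilyl)oxy]-3-methyl-3-(3-methylbut-2-en-1-yl)-2-(prop-2-en-1-yl)cyclohexan-1-one (C2 epimers) | CC(C)(C)[Si](C)(C)O[C@@H]1CCC(=O)C(CC=C)[C@@]1(C)CC=C(C)C | intermediate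
10 | (3R,4R)-4-hydroxy-3-methyl-3-(3-methylbut-2-en-1-yl)-2-(prop-2-en-1-yl)cyclohexan-1-one (C2 epimers) | O[C@@H]1CCC(=O)C(CC=C)[C@@]1(C)CC=C(C)C | intermediate
11 | epoxide of 10 at the prenyl double bond (not isolated) | O[C@@H]1CCC(=O)C(CC=C)[C@@]1(C)CC1OC1(C)C | intermediate
12 | (4aR,5R,8aR)-3-hydroxy-2,2,4a-trimethyl-5-(prop-2-en-1-yl)octahydro-6H-chromen-6-one (C3 epimers) | CC1(C)O[C@@H]2CCC(=O)[C@H](CC=C)[C@@]2(C)CC1O | intermediate
13 | (4aR,5R,6S,8aR)-2,2,4a,6-tetramethyl-5-(prop-2-en-1-yl)octahydro-2H-chromene-3,6-diol (C3 epimers) | CC1(C)O[C@@H]2CC[C@](C)(O)[C@H](CC=C)[C@@]2(C)CC1O | intermediate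
14 | (4aR,5R,6S,8aR)-6-hydroxy-2,2,4a,6-tetramethyl-5-(prop-2-en-1-yl)hexahydro-2H-chromen-3(4H)-one | CC1(C)O[C@@H]2CC[C@](C)(O)[C@H](CC=C)[C@@]2(C)CC1=O | intermediate
15 | 6-O-triethylsilyl ether of 14 | CC1(C)O[C@@H]2CC[C@](C)(O[Si](CC)(CC)CC)[C@H](CC=C)[C@@]2(C)CC1=O | intermediate
16 | 4-(trimethylsilyl) derivative of 17 (C4 epimers; not isolated) | CC1(C)O[C@@H]2CC[C@](C)(O[Si](CC)(CC)CC)[C@H](CC=C)[C@@]2(C)CC([Si](C)(C)C)C1=O | intermediate
17 | (5aR,6R,7S,9aR)-2,2,5a,7-tetramethyl-6-(prop-2-en-1-yl)-7-(triethylsilyloxy)octahydro-1-benzoxepin-3(2H)-one | CC1(C)O[C@@H]2CC[C@](C)(O[Si](CC)(CC)CC)[C@H](CC=C)[C@@]2(C)CCC1=O | intermediate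
18 | (3R,5aR,6R,7S,9aR)-2,2,5a,7-tetramethyl-6-(prop-2-en-1-yl)-7-(triethylsilyloxy)decahydro-1-benzoxepin-3-ol | CC1(C)O[C@@H]2CC[C@](C)(O[Si](CC)(CC)CC)[C@H](CC=C)[C@@]2(C)CC[C@H]1O | intermediate
19 | 3,7-bis(triethylsilyl) ether of the 6-allyl benzoxepine diol | CC1(C)O[C@@H]2CC[C@](C)(O[Si](CC)(CC)CC)[C@H](CC=C)[C@@]2(C)CC[C@H]1O[Si](CC)(CC)CC | intermediate
20 | ozonide (1,2,4-trioxolane) of 19 (not isolated) | CC1(C)O[C@@H]2CC[C@](C)(O[Si](CC)(CC)CC)[C@H](CC3OCOO3)[C@@]2(C)CC[C@H]1O[Si](CC)(CC)CC | intermediate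
21 | 2-[(3R,5aR,6R,7S,9aR)-2,2,5a,7-tetramethyl-3,7-bis(triethylsilyloxy)decahydro-1-benzoxepin-6-yl]acetaldehyde | CC1(C)O[C@@H]2CC[C@](C)(O[Si](CC)(CC)CC)[C@H](CC=O)[C@@]2(C)CC[C@H]1O[Si](CC)(CC)CC | intermediate
22 | 4,4-dimethylcyclohex-2-en-1-one | CC1(C)CCC(=O)C=C1 | starting material
23 | bromomagnesium enolate of (R)-3-(but-3-en-1-yl)-4,4-dimethylcyclohexanone (not isolated) | C=CCC[C@@H]1C=C(O[Mg]Br)CCC1(C)C | intermediate
24 | (R)-3-(but-3-en-1-yl)-4,4-dimethylcyclohex-1-en-1-yl trifluoromethanesulfonate | C=CCC[C@@H]1C=C(OS(=O)(=O)C(F)(F)F)CCC1(C)C | intermediate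
25 | (R)-3-(but-3-en-1-yl)-4,4-dimethylcyclohex-1-ene | C=CCC[C@@H]1C=CCCC1(C)C | intermediate
26 | (R)-4-(6,6-dimethylcyclohex-2-en-1-yl)butan-2-one | CC(=O)CC[C@@H]1C=CCCC1(C)C | intermediate
27 | (R)-5,5-dimethyl-4-(3-oxobutyl)cyclohex-2-en-1-one | CC(=O)CC[C@@H]1C=CC(=O)CC1(C)C | intermediate
28 | (1R,3aR,7aR)-1-hydroxy-1,4,4-trimethyloctahydro-6H-inden-6-one | O=C1CC(C)(C)[C@@H]2CC[C@@](C)(O)[C@@H]2C1 | intermediate
29 | bis(triethylsilyl) derivative of 28 (enol ether towards the ring fusion, tertiary silyl ether) | CC[Si](CC)(CC)OC1=C[C@@H]2[C@@H](CC[C@@]2(C)O[Si](CC)(CC)CC)C(C)(C)C1 | intermediate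
30 | siloxycyclopropane from 29 (cyclopropane stereocentres undefined) | CC[Si](CC)(CC)OC13CC(C)(C)[C@@H]2CC[C@@](C)(O[Si](CC)(CC)CC)[C@@H]2C1C3 | intermediate
31 | ring-enlarged β-chloro ketone (not isolated) | O=C1CC(C)(C)[C@@H]2CC[C@@](C)(O[Si](CC)(CC)CC)[C@@H]2C(Cl)C1 | intermediate
32 | cis-fused 1,4,4-trimethyl-1-(triethylsilyloxy)-2,3,3a,4,5,8a-hexahydroazulen-6(1H)-one (silyloxy cis to ring-fusion H) | O=C1CC(C)(C)[C@@H]2CC[C@@](C)(O[Si](CC)(CC)CC)[C@@H]2C=C1 | intermediate
33 | aldol adduct of 32 and 21 (epimers at C5′ and carbinol) | CC1(C)O[C@@H]2CC[C@](C)(O[Si](CC)(CC)CC)[C@H](CC(O)C3C(C)(C)[C@@H]4CC[C@@](C)(O[Si](CC)(CC)CC)[C@@H]4C=CC3=O)[C@@]2(C)CC[C@H]1O[Si](CC)(CC)CC | intermediate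
34 | mesylate of 33 (not isolated) | CC1(C)O[C@@H]2CC[C@](C)(O[Si](CC)(CC)CC)[C@H](CC(OS(C)(=O)=O)C3C(C)(C)[C@@H]4CC[C@@](C)(O[Si](CC)(CC)CC)[C@@H]4C=CC3=O)[C@@]2(C)CC[C@H]1O[Si](CC)(CC)CC | intermediate
35 | cross-conjugated dienone (exocyclic alkylidene at C5′, E/Z) | CC1(C)O[C@@H]2CC[C@](C)(O[Si](CC)(CC)CC)[C@H](CC=C3C(C)(C)[C@@H]4CC[C@@](C)(O[Si](CC)(CC)CC)[C@@H]4C=CC3=O)[C@@]2(C)CC[C@H]1O[Si](CC)(CC)CC | intermediate
36 | saturated C6′ ketone (H-5′ cis to ring-fusion H) | CC1(C)O[C@@H]2CC[C@](C)(O[Si](CC)(CC)CC)[C@H](CC[C@@H]3C(C)(C)[C@@H]4CC[C@@](C)(O[Si](CC)(CC)CC)[C@@H]4CCC3=O)[C@@]2(C)CC[C@H]1O[Si](CC)(CC)CC | intermediate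
37 | C6′ enol triflate (C6′=C7′) | CC1(C)O[C@@H]2CC[C@](C)(O[Si](CC)(CC)CC)[C@H](CC[C@@H]3C(C)(C)[C@@H]4CC[C@@](C)(O[Si](CC)(CC)CC)[C@@H]4CC=C3OS(=O)(=O)C(F)(F)F)[C@@]2(C)CC[C@H]1O[Si](CC)(CC)CC | intermediate
38 | tris(triethylsilyl) ether of 39 | CC1(C)O[C@@H]2CC[C@](C)(O[Si](CC)(CC)CC)[C@H](CC[C@@H]3C(C)(C)[C@@H]4CC[C@@](C)(O[Si](CC)(CC)CC)[C@@H]4CC=C3C)[C@@]2(C)CC[C@H]1O[Si](CC)(CC)CC | intermediate
39 | triol alkene (sipholenol A skeleton) | CC1(C)O[C@@H]2CC[C@](C)(O)[C@H](CC[C@@H]3C(C)(C)[C@@H]4CC[C@@](C)(O)[C@@H]4CC=C3C)[C@@]2(C)CC[C@H]1O | intermediate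
40 | trans-bromohydrin (Br at C7′ anti to the side chain, OH at C6′; not isolated) | CC1(C)O[C@@H]2CC[C@](C)(O)[C@H](CC[C@@H]3C(C)(C)[C@@H]4CC[C@@](C)(O)[C@@H]4C[C@@H](Br)[C@]3(C)O)[C@@]2(C)CC[C@H]1O | intermediate
41 | CNP0216138.1 | CC1(C)O[C@@H]2CC[C@](C)(O)[C@H](CC[C@@H]3C(C)(C)[C@@H]4CC[C@@](C)(O)[C@@H]4C[C@@H]4O[C@@]43C)[C@@]2(C)CC[C@H]1O | target

**Step count and risks**
Total steps: 30. Longest linear sequence: 22 steps (steps 1–15, then 24–30); the right half (steps 16–23) is made separately and joined in step 24.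

Steps most likely to fail:

1. Step 5. The allylic copper reagent may add 1,2 to the carbonyl, couple through its substituted terminus, or attack the crowded β-carbon with poor facial selectivity. Fallback, from 6: prenylmagnesium chloride without copper (THF, −78 °C) is allowed to add 1,2 through its γ-carbon to give the dienol 4-[(tert-butyldimethylsilyl)oxy]-3-methyl-1-(2-methylbut-3-en-2-yl)cyclohex-2-en-1-ol F1, of which the diastereomer with the allyl unit trans to the silyloxy group is separated. Its potassium alkoxide (KH, 18-crown-6, THF, 0 °C → rt) should undergo anionic oxy-Cope rearrangement, delivering the allyl unit suprafacially to the β-carbon as a prenyl group. Silylation of the resulting enolate with Me3SiCl rejoins the route at 7.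

2. Step 26. Hydrogen may be delivered to the exocyclic alkene with poor facial selectivity, giving the C5′ epimer. Fallback, from 35: the less hindered ring alkene alone is hydrogenated with RhCl(PPh3)3/H2 to give the exocyclic enone F2. Conjugate reduction with [(Ph3P)CuH]6 (benzene, rt) then forms the C5′ enolate, which is protonated kinetically from the open face by a hindered phenol (2,6-di-tert-butyl-4-methylphenol) to arrive at 36.

3. Step 30. The bromonium ion may form on the other alkene face or be opened by a neighbouring hydroxyl, leading to the epimeric epoxide or a bromo ether. Fallback, from 39: direct oxygen transfer with mCPBA/NaHCO3 (CH2Cl2, 0 °C), which attacks the face on which the bromonium ion would have formed, leads to 41 without new intermediates.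

Further compounds
F1 | step 5 | (1S,4R)-4-[(tert-butyldimethylsilyl)oxy]-3-methyl-1-(2-methylbut-3-en-2-yl)cyclohex-2-en-1-ol (allyl unit trans to OTBS; configuration as in the SMILES) | CC(C)(C)[Si](C)(C)O[C@@H]1CC[C@@](O)(C(C)(C)C=C)C=C1C
F2 | step 26 | exocyclic enone (ring C7′–C8′ saturated, C5′ alkylidene retained) | CC1(C)O[C@@H]2CC[C@](C)(O[Si](CC)(CC)CC)[C@H](CC=C3C(C)(C)[C@@H]4CC[C@@](C)(O[Si](CC)(CC)CC)[C@@H]4CCC3=O)[C@@]2(C)CC[C@H]1O[Si](CC)(CC)CC
F0 | step 30 | none | none
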